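Atom labels in the prose follow the benzofuran numbering of the target (O1, C2, C3, C3a, C4–C7, C7a; ring A is the carbocycle, ring B the furan ring), also for monocyclic intermediates. Systematic names carry their own locants. Compound numbers are those of the list after the steps.

## The problem

The target is a 3,3a,4,5-tetrahydrobenzofuran-6(2H)-one. A cyclohexenone (ring A) and a dihydrofuran (ring B) share the C3a–C7a bond, and O1, C7a, C7 and the C6 carbonyl form a vinylogous ester that spans both rings. C3a is quaternary (allyl, C3, C4 and the sp2 carbon C7a) and cannot be corrected once made, so its absolute configuration must come from the step that creates it. The other three centres can be steered by it. C5 is α to the C6 carbonyl and equilibrates through the enol. C2 is a benzylic ether carbon with an electron-rich aryl group and opens reversibly under acid. C3 can exchange through the alkene that the C2 cation forms by proton loss. The ring fusion holds the allyl group pseudo-axial on ring A and tilts C3 to the opposite face. The methyl group cis to allyl, the aryl group trans to methyl and the methoxy group trans to allyl are then all pseudo-equatorial, so the target should be the thermodynamic diastereomer. Sensitive groups are the terminal allyl alkene (hydrogenation, hydroboration, electrophilic halogen or mercury reagents, hot strong acid), the acid-labile C2–O1 bond, the epimerisable α-methoxy ketone and the vinylogous ester. The feature that opens the route is the oxygen pattern of ring A: O on C7a, carbonyl at C6 and methoxy at C5 are the oxygens of a 4-methoxyacetoacetate dienol ether, while C4 and C3a are the methylene and α-carbons of a 2-allyl vinyl ketone whose acetyl group is C3 with its methyl attached.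

## Retrosynthesis

Ring B (15 ⇒ 13). The O1–C2 bond and the C3–H bond are cut, which returns 15 to the tertiary carbinol 13, a cyclohexane-1,3-dione in which C2 is still a benzylic methylene group. Forward, acid removes water to give styrene 14, protonates it at C3, and the C7a enol oxygen traps the benzylic cation at C2. The neighbouring cuts are weaker: O1–C7a would need a stereodefined secondary alcohol on an open chain beside the quaternary carbon, and C3–C3a would need the quaternary centre to be made on an aromatic ring. The chosen cut removes two stereocentres (C2, C3) and relaxes a third (C5), so 13 has C3a as its only fixed stereocentre. It asks that the reversible events (C2–O1 ionisation, proton loss and return at C3, enolisation at C5) reach the thermodynamic isomer before the allyl group is protonated.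

Aryl half (13 ⇒ 10 + 11). The C2–C3 bond is cut: the benzyl Grignard reagent 12, made from chloride 11, adds to the acetyl carbonyl of 10. An olefination at this carbonyl would give 14 directly but suits a methyl ketone on a quaternary carbon poorly; a carbonyl addition does not have that limit. The cut removes the whole aryl half (ten carbons) and leaves the C12 trione 10. The forward reaction must pick the acetyl group out of three carbonyls, which is arranged by carrying the 1,3-dione as its enolate.

Ring A (10 ⇒ 5 + 8). C4–C5 and C3a–C7a are cut in a retro-(4+2) sense. Diene 8 supplies C5, C6, C7 and C7a with all three ring oxygens; enone 5 supplies C4, C3a, the allyl group and C3 as an acetyl group. Annulations through C6–C7 or C7–C7a would bring the carbons but leave the C5 and C7a oxygens to separate oxidations. The primary adduct 9 has a silyl enol ether at C6 and a mixed silyl methyl ketal at C7a. On hydrolysis such a ketal collapses to the carbonyl and gives up methanol, so the isolable product is the dione 10, not a methyl enol ether. That is no loss: 10 carries the free C7a enol that step 7 needs, and its enolate shields ring A in step 6. The precursors are two open-chain compounds without stereocentres. The forward reaction must join the methoxy-bearing diene terminus to the methylene carbon, add to C=C rather than C=O, and choose one face of the enone; the last is the task of a chiral oxazaborolidinium Lewis acid. Diene 8 is drawn with the C4 methoxy group cis to the C3 silyloxy group, so that it points outward in the s-cis conformer. Endo or exo approach affects only C5, which is equilibrated later.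

Enone (5 ⇒ 3 + 4; 3 ⇒ 1 + 2). The C=CH2 bond is cut by a Horner–Wadsworth–Emmons disconnection to phosphonate 3 and formaldehyde 4, and the allyl–carbon bond of 3 to phosphonate 1 and allyl bromide 2. Direct aminomethylation and elimination on the parent methyl ketone would be shorter but would have to tell its methyl from its methylene α-position. Here phosphorus marks the carbon that becomes the alkene, so the regiochemistry is fixed by construction. Both forward steps are standard and use commercial materials.

Diene (8 ⇒ 7 ⇒ 6). Two O–Si bonds are cut in turn: the ketene-acetal silyl group back to the silyloxy enoate 7, and the enol silyl group back to methyl 4-methoxy-3-oxobutanoate 6. This is the usual two-stage silylation of a β-keto ester. The forward sequence must deprotonate 7 at the methoxymethylene carbon and keep moisture out.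

## Roads not taken

Alternative 1: The cut is O1–C7a, made while ring A is still a 4,4-disubstituted cyclohexa-2,5-dienone. In dienone A2 the quaternary carbon is not yet a stereocentre, and K2CO3 in methanol lets the C2 hydroxyl add 5-exo to the β-carbon of one of the two enone arms to give the cis-fused bicycle A1.
- Merits: C2 and C3 are made beforehand on an open chain by reagent-controlled aldol or crotylation chemistry, the fusion can only be cis, and C3a is fixed by group selection instead of a catalyst. In the control of C2 and C3 this road is better than the chosen one.
- Weak points: A1 has the wrong oxidation pattern. It has no methoxy group at C5 and a C4=C5 enone in place of the C7=C7a enol ether. The enone must be reduced, C5 methoxylated and C7–C7a dehydrogenated with regiocontrol between the two α-positions of C6, all beside an allyl group. The oxa-Michael step is reversible, so the choice between the diastereotopic arms rests on a small energy difference. A2 itself needs a hindered para-quaternary dienone.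
- Comparison: the chosen plan installs all three ring A oxygens and the C7=C7a unsaturation in its ring-forming events and needs far fewer operations after the key step. Against the cleaner C2/C3 control of this road it has only the conformational bias of the fused system and a fallback.

Alternative 2: The cut is C3a–C7a at the radical level. The phenylseleno ester A4 gives, with (Me3Si)3SiH and azobisisobutyronitrile, an acyl radical at C7a that adds 6-exo to C3a of a tetrasubstituted aryl enone; the C3 radical takes hydrogen from the silane to give ketal A3.
- Merits: radical addition tolerates the congestion of a quaternary centre better than most polar bond formations, the conditions are neutral, and the retained C2 ketone is a handle for setting C2 by reduction before ring B closes by condensation onto C7a. In tolerance of steric crowding this road is arguably better than a cycloaddition that joins a quaternary carbon to a ketal carbon.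
- Weak points: C3a, C3 and later C2 must all be derived from the single C5 stereocentre of A4, the one centre that is mobile in the target. C3a would rely on 1,3-induction and C3 on acyclic hydrogen abstraction. Addition of a nucleophilic acyl radical to a fully substituted β-carbon is slow, so premature reduction and decarbonylation compete. A4 is a long linear construction (tetrasubstituted enone of defined geometry, ketal, selenoester).
- Comparison: the chosen plan is convergent and controls C3a with a catalyst, which this road cannot offer; it pays with the steric demand of its cycloaddition.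

Alternative 3: The cut is C3–C3a on an aromatic ring A. In mesylate A6 the C6 phenoxide, tethered through O1–C2, displaces the secondary C3 mesylate with its para carbon C3a (5-exo-tet) to give the cross-conjugated dienone A5.
- Merits: it is the shortest road on paper. C2 and C3 come from asymmetric oxidation of a propenylarene, and the displacement sets C3 by inversion, so C2/C3 control is better than in the chosen plan.
- Weak points: C7, the unsubstituted ortho carbon next to C7a, closes the same ring size and leads to a rearomatised dihydrobenzofuran, so ipso attack at the allyl-bearing C3a must win against the sterically and thermodynamically favoured course. The secondary mesylate has a neighbouring aryl group and ether oxygen that can participate and scramble C3. A5 still needs its C4=C5 bond reduced chemoselectively with control at C5, and 3a-allyl dienones of this kind rearrange readily.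
- Comparison: the chosen plan forms ring A with unambiguous regiochemistry and at the correct oxidation level. Against the superior C2/C3 control of this road it has only an equilibration.

Key step: step 5

Assumption 1: the oxazaborolidinium ion derived from (S)-α,α-diphenylprolinol is taken to expose the face of 5 that leads to the 3aR series; the sense of induction for an α-branched acyclic enone would be checked on 10, and the enantiomeric catalyst used if it proved opposite.

Assumption 2: 9, 10, 13 and 14 are drawn with the C5 configuration of the target although this centre is mobile until step 7 and they may be handled as C5 epimer mixtures; 7 is an E/Z mixture whose geometry is lost in step 4.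

## Steps

Step 1
Reactants: 1 dimethyl (2-oxopropyl)phosphonate; 2 allyl bromide (3-bromoprop-1-ene)
Product: 3 dimethyl (2-oxohex-5-en-3-yl)phosphonate
Conditions: NaH, THF, 0 °C; then 2, 0 °C → rt
Reagents that add atoms: none
Why: C-Alkylation of the sodium enolate of a β-ketophosphonate with a reactive allylic halide; the carbon between P=O and C=O is the only nucleophilic site, and a slight excess of 1 limits double allylation.

Step 2
Reactants: 3 dimethyl (2-oxohex-5-en-3-yl)phosphonate; 4 formaldehyde (37% aqueous solution)
Product: 5 3-methylidenehex-5-en-2-one
Conditions: K2CO3, H2O–THF, rt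
Reagents that add atoms: none
Why: Horner–Wadsworth–Emmons olefination with formaldehyde, the standard route from α-alkyl β-ketophosphonates to α-methylene ketones; the phosphorus-bearing carbon becomes the alkene carbon, so the methylene group can only arise at C3. The volatile, dimerisation-prone enone is extracted into pentane, kept cold over a trace of 2,6-di-tert-butyl-4-methylphenol and used promptly.

Step 3
Reactants: 6 methyl 4-methoxy-3-oxobutanoate
Product: 7 methyl 4-methoxy-3-(trimethylsilyloxy)but-2-enoate
Conditions: Me3SiCl, Et3N, toluene, rt
Reagents that add atoms: chlorotrimethylsilane, C[Si](C)(C)Cl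
Why: O-Silylation of the enol of a β-keto ester under amine-base conditions (soft enolisation), the usual first stage of bis(silyloxy)diene synthesis; the ammonium salt is filtered off and 7 is distilled.

Step 4
Reactants: 7 methyl 4-methoxy-3-(trimethylsilyloxy)but-2-enoate
Product: 8 (1E,3Z)-1,4-dimethoxy-1,3-bis(trimethylsilyloxy)buta-1,3-diene
Conditions: LiN(iPr)2, THF, −78 °C; Me3SiCl, −78 → 0 °C
Reagents that add atoms: chlorotrimethylsilane, C[Si](C)(C)Cl
Why: γ-Deprotonation of the silyloxy enoate at the methoxymethylene carbon and O-silylation of the ester dienolate, the standard second stage for 1,3-bis(silyloxy)buta-1,3-dienes. The C4 methoxy group is expected cis to the C3 silyloxy group (outward in the s-cis conformer); neither double-bond geometry affects the final stereochemistry, because C7a becomes trigonal and C5 is equilibrated.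

Step 5
Reactants: 5 3-methylidenehex-5-en-2-one; 8 (1E,3Z)-1,4-dimethoxy-1,3-bis(trimethylsilyloxy)buta-1,3-diene
Product: 10 (4R,6R)-4-acetyl-6-methoxy-4-(prop-2-en-1-yl)cyclohexane-1,3-dione, via silyl cycloadduct 9 (not isolated)
Conditions: (3aS)-1-(2-methylphenyl)-3,3-diphenyltetrahydro-1H,3H-pyrrolo[1,2-c][1,3,2]oxazaborole (C24H24BNO, 20 mol%), HN(SO2CF3)2 (18 mol%), Ph3PO (25 mol%), CH2Cl2, −78 → −40 °C; then 1 M HCl, THF, 0 °C
Reagents that add atoms: none
Why: Proposed new method: the triflimide-activated oxazaborolidinium ion binds the ketone oxygen of 5, and diene 8, polarised by its oxygen donors, bonds through its methoxy-bearing terminus (C5) to the unhindered methylene carbon (C4) and through its ketene-acetal carbon (C7a) to the α-carbon (C3a) in a concerted but strongly asynchronous (4+2) cycloaddition, at the stepwise limit a Mukaiyama–Michael addition followed by collapse of the boron enolate onto the silyloxycarbenium carbon. The closest known reactions are oxazaborolidinium-catalysed Diels–Alder reactions of 2-substituted acroleins and enones with silyloxydienes, Mukaiyama–Michael additions of trimethylsilyl ketene acetals to enones under the same catalysts with Ph3PO as a trap for Me3Si+, and uncatalysed or achiral Lewis-acid (4+2) reactions of 1,3-bis(silyloxy)dienes with enones; what has not been shown is a bis(silyloxy)diene with an α-branched acyclic enone under a chiral catalyst. Ring A closes in the (4+2) mode by formation of C4–C5 and C3a–C7a. C3a is set by the catalyst, whose aryl groups shield one face of the bound enone so that both bonds form on the open face; C5 and the ketal carbon C7a arise as mixtures, of which C7a is erased on hydrolysis and C5 is equilibrated in step 7. The step needs regioselectivity, which diene polarisation secures, addition to C=C rather than C=O, which the hindered carbonyl carbon and the free methylene carbon secure, and enantiofacial selectivity, which depends on the chiral catalyst outrunning silyl-cation catalysis, hence the low temperature and the phosphine oxide. Aqueous HCl then cleaves the C6 silyl enol ether and collapses the C7a silyl methyl ketal to the carbonyl with loss of methanol, giving dione 10, which exists largely as its enol.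

Step 6
Reactants: 10 (4R,6R)-4-acetyl-6-methoxy-4-(prop-2-en-1-yl)cyclohexane-1,3-dione; 11 5-(chloromethyl)-1,2,3-trimethoxybenzene (3,4,5-trimethoxybenzyl chloride)
Product: 13 (4R,6R)-4-[(2RS)-2-hydroxy-1-(3,4,5-trimethoxyphenyl)propan-2-yl]-6-methoxy-4-(prop-2-en-1-yl)cyclohexane-1,3-dione, via (3,4,5-trimethoxybenzyl)magnesium chloride 12 (not isolated)
Conditions: 11, Mg, THF, 0 °C; anhydrous CeCl3, THF, −78 °C; add 10 pretreated with LiN(SiMe3)2 (1.05 equiv), THF, −78 → −40 °C; aq. NH4Cl, then 1 M HCl to pH 3
Reagents that add atoms: none
Why: CeCl3-promoted Grignard addition to a hindered, enolisable methyl ketone; the acidic 1,3-dione is first converted into its lithium enolate, which is inert to nucleophiles, so the acetyl group is the only electrophilic carbonyl. The new carbinol centre forms without control and is erased in step 7.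

Step 7
Reactants: 13 (4R,6R)-4-[(2RS)-2-hydroxy-1-(3,4,5-trimethoxyphenyl)propan-2-yl]-6-methoxy-4-(prop-2-en-1-yl)cyclohexane-1,3-dione
Product: 15 (2R,3R,3aR,5R)-5-methoxy-3-methyl-3a-(prop-2-en-1-yl)-2-(3,4,5-trimethoxyphenyl)-3,3a,4,5-tetrahydro-1-benzofuran-6(2H)-one, via styrene dione 14 (not isolated)
Conditions: CF3SO3H (0.2 equiv), CH2Cl2, 0 °C → rt
Reagents that add atoms: none
Why: Acid-catalysed E1 dehydration gives styrene 14, protonation at C3 gives the 3,4,5-trimethoxybenzylic cation at C2, and the C7a enol oxygen captures it in a five-membered ring (intramolecular acid-catalysed hydroalkoxylation of a styrene by a 1,3-dione enol). C3a is untouched; C2 (C–O ionisation), C3 (proton loss and return through 14) and C5 (enolisation) are reversible and should settle in the arrangement the ring fusion favours, with aryl trans to methyl, methyl cis to allyl and methoxy trans to allyl, all pseudo-equatorial. The trisubstituted styrene is protonated far more readily than the terminal allyl alkene, which defines the usable acidity and time.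

## Compound list

1 | dimethyl (2-oxopropyl)phosphonate | CC(=O)CP(=O)(OC)OC | starting material
2 | allyl bromide (3-bromoprop-1-ene) | C=CCBr | starting material
3 | dimethyl (2-oxohex-5-en-3-yl)phosphonate (racemic; the stereocentre is lost in step 2) | C=CCC(C(C)=O)P(=O)(OC)OC | intermediate
4 | formaldehyde (37% aqueous solution) | C=O | starting material
5 | 3-methylidenehex-5-en-2-one | C=CCC(=C)C(C)=O | intermediate
6 | methyl 4-methoxy-3-oxobutanoate | COCC(=O)CC(=O)OC | starting material
7 | methyl 4-methoxy-3-(trimethylsilyloxy)but-2-enoate (E/Z mixture) | COCC(O[Si](C)(C)C)=CC(=O)OC | intermediate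
8 | (1E,3Z)-1,4-dimethoxy-1,3-bis(trimethylsilyloxy)buta-1,3-diene | CO/C=C(O[Si](C)(C)C)/C=C(\OC)O[Si](C)(C)C | intermediate
9 | 1-[(1R)-2,5-dimethoxy-1-(prop-2-en-1-yl)-2,4-bis(trimethylsilyloxy)cyclohex-3-en-1-yl]ethan-1-one (mixture at C2 and C5; not isolated) | C=CC[C@]1(C(C)=O)CC(OC)C(O[Si](C)(C)C)=CC1(OC)O[Si](C)(C)C | intermediate
10 | (4R,6R)-4-acetyl-6-methoxy-4-(prop-2-en-1-yl)cyclohexane-1,3-dione (largely enolised; C6 mobile) | C=CC[C@]1(C(C)=O)C[C@@H](OC)C(=O)CC1=O | intermediate
11 | 5-(chloromethyl)-1,2,3-trimethoxybenzene (3,4,5-trimethoxybenzyl chloride) | COc1cc(CCl)cc(OC)c1OC | starting material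
12 | (3,4,5-trimethoxybenzyl)magnesium chloride (not isolated) | COc1cc(C[Mg]Cl)cc(OC)c1OC | intermediate
13 | (4R,6R)-4-[(2RS)-2-hydroxy-1-(3,4,5-trimethoxyphenyl)propan-2-yl]-6-methoxy-4-(prop-2-en-1-yl)cyclohexane-1,3-dione (carbinol epimers) | C=CC[C@]1(C(C)(O)Cc2cc(OC)c(OC)c(OC)c2)C[C@@H](OC)C(=O)CC1=O | intermediate
14 | (4R,6R)-6-methoxy-4-(prop-2-en-1-yl)-4-[(1E)-1-(3,4,5-trimethoxyphenyl)prop-1-en-2-yl]cyclohexane-1,3-dione (not isolated) | C=CC[C@]1(/C(C)=C/c2cc(OC)c(OC)c(OC)c2)C[C@@H](OC)C(=O)CC1=O | intermediate
15 | (2R,3R,3aR,5R)-5-methoxy-3-methyl-3a-(prop-2-en-1-yl)-2-(3,4,5-trimethoxyphenyl)-3,3a,4,5-tetrahydro-1-benzofuran-6(2H)-one | C=CC[C@]12C[C@@H](OC)C(=O)C=C1O[C@@H](c1cc(OC)c(OC)c(OC)c1)[C@@H]2C | target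

## Step count and risks

Total: 7 steps. Longest linear sequence: 5 steps (1, 2, 5, 6, 7 or 3, 4, 5, 6, 7).

Step 5 (key step, labelled as a proposed new method). Several things may go wrong. The diene may transfer a silyl group to the catalyst and start an achiral silyl-cation-catalysed pathway, which would erode the enantiomeric purity. The Brønsted-acidic catalyst may protodesilylate the diene. The reaction may stop after the first bond (Michael addition, or an inverse-demand hetero-cycloaddition across the enone), because closure between the quaternary carbon and the ketal carbon is congested. Face selectivity on an α-branched acyclic enone may be poor or of the opposite sense. The fallback uses known chemistry and sets out from 5 and 8. Uncatalysed cycloaddition in toluene at 60–80 °C (or with ZnCl2), followed by the hydrolysis of step 5, gives through the racemic silyl cycloadduct F1 the racemic 4-acetyl-6-methoxy-4-(prop-2-en-1-yl)cyclohexane-1,3-dione F2. Steps 6 and 7 turn this into the racemic carbinol F3 and, through the racemic styrene dione F4, into the racemic tetrahydrobenzofuranone F5. Its enantiomers are separated by preparative chromatography on a polysaccharide chiral stationary phase, and the route is rejoined at 15.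

Step 7. Equilibration at C3 and C2 may be incomplete, leaving ring B as a mixture. The benzylic cation may be diverted to C7 (C-alkylation) or the tertiary cation to a Wagner–Meerwein shift. On long exposure the allyl alkene may be protonated and captured irreversibly by the enol oxygen. The fallback builds ring B from a C2 alcohol under mild acid and sets out from 10. Wittig methoxymethylenation of the acetyl group with Ph3P=CHOMe (excess, generated with NaN(SiMe3)2; the first equivalent deprotonates the dione) gives the enol ether (4R,6R)-6-methoxy-4-(1-methoxyprop-1-en-2-yl)-4-(prop-2-en-1-yl)cyclohexane-1,3-dione F6. Dilute aqueous HCl hydrolyses it to the aldehyde, which closes onto the C7a enol oxygen as the lactol (3R,3aR,5R)-2-hydroxy-5-methoxy-3-methyl-3a-(prop-2-en-1-yl)-3,3a,4,5-tetrahydro-1-benzofuran-6(2H)-one F7. In F7 the C3 methyl group can equilibrate through the open aldehyde to the pseudo-equatorial position cis to allyl without any cation. Commercial 3,4,5-trimethoxyphenylmagnesium bromide (excess) adds to the open aldehyde form to give the benzylic alcohol (4R,6R)-4-[(1RS,2R)-1-hydroxy-1-(3,4,5-trimethoxyphenyl)propan-2-yl]-6-methoxy-4-(prop-2-en-1-yl)cyclohexane-1,3-dione F8. Camphorsulfonic acid in CH2Cl2 ionises only this electron-rich secondary benzylic alcohol, and closure trans to the methyl group returns the route at 15.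

Step 6. Homocoupling may occur during formation of the electron-rich benzylic Grignard reagent. The dione enolate may be poorly soluble, leading to incomplete addition. The acetyl group may be enolised instead of attacked. The fallback replaces the enolate shield by a covalent mask and sets out from 10. Acid-catalysed enol etherification (HC(OMe)3, MeOH, p-toluenesulfonic acid) should put the methyl group mainly on the less hindered C6 oxygen, giving (4R,6R)-6-acetyl-3,4-dimethoxy-6-(prop-2-en-1-yl)cyclohex-2-en-1-one F9. Its ring carbonyl is conjugated and flanked by the quaternary carbon, so the CeCl3-promoted addition of 12 occurs at the acetyl group in homogeneous solution and gives (4R,6R)-6-[(2RS)-2-hydroxy-1-(3,4,5-trimethoxyphenyl)propan-2-yl]-3,4-dimethoxy-6-(prop-2-en-1-yl)cyclohex-2-en-1-one F10. Dilute aqueous HCl in THF hydrolyses the vinylogous ester and returns the route at 13.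

## Further compounds

F1 | step 5 | racemic 1-[2,5-dimethoxy-1-(prop-2-en-1-yl)-2,4-bis(trimethylsilyloxy)cyclohex-3-en-1-yl]ethan-1-one | C=CCC1(C(C)=O)CC(OC)C(O[Si](C)(C)C)=CC1(OC)O[Si](C)(C)C
F2 | step 5 | racemic 4-acetyl-6-methoxy-4-(prop-2-en-1-yl)cyclohexane-1,3-dione | C=CCC1(C(C)=O)CC(OC)C(=O)CC1=O
F3 | step 5 | racemic 4-[2-hydroxy-1-(3,4,5-trimethoxyphenyl)propan-2-yl]-6-methoxy-4-(prop-2-en-1-yl)cyclohexane-1,3-dione | C=CCC1(C(C)(O)Cc2cc(OC)c(OC)c(OC)c2)CC(OC)C(=O)CC1=O
F4 | step 5 | racemic 6-methoxy-4-(prop-2-en-1-yl)-4-[(1E)-1-(3,4,5-trimethoxyphenyl)prop-1-en-2-yl]cyclohexane-1,3-dione | C=CCC1(/C(C)=C/c2cc(OC)c(OC)c(OC)c2)CC(OC)C(=O)CC1=O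
F5 | step 5 | racemic (2R*,3R*,3aR*,5R*)-5-methoxy-3-methyl-3a-(prop-2-en-1-yl)-2-(3,4,5-trimethoxyphenyl)-3,3a,4,5-tetrahydro-1-benzofuran-6(2H)-one (15 with its enantiomer; the SMILES shows the enantiomer) | C=CC[C@@]12C[C@H](OC)C(=O)C=C1O[C@H](c1cc(OC)c(OC)c(OC)c1)[C@H]2C
F6 | step 7 | (4R,6R)-6-methoxy-4-(1-methoxyprop-1-en-2-yl)-4-(prop-2-en-1-yl)cyclohexane-1,3-dione (E/Z mixture) | C=CC[C@]1(C(C)=COC)C[C@@H](OC)C(=O)CC1=O
F7 | step 7 | (3R,3aR,5R)-2-hydroxy-5-methoxy-3-methyl-3a-(prop-2-en-1-yl)-3,3a,4,5-tetrahydro-1-benzofuran-6(2H)-one (anomers) | C=CC[C@]12C[C@@H](OC)C(=O)C=C1OC(O)[C@@H]2C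
F8 | step 7 | (4R,6R)-4-[(1RS,2R)-1-hydroxy-1-(3,4,5-trimethoxyphenyl)propan-2-yl]-6-methoxy-4-(prop-2-en-1-yl)cyclohexane-1,3-dione | C=CC[C@]1([C@@H](C)C(O)c2cc(OC)c(OC)c(OC)c2)C[C@@H](OC)C(=O)CC1=O
F9 | step 6 | (4R,6R)-6-acetyl-3,4-dimethoxy-6-(prop-2-en-1-yl)cyclohex-2-en-1-one | C=CC[C@]1(C(C)=O)C[C@@H](OC)C(OC)=CC1=O
F10 | step 6 | (4R,6R)-6-[(2RS)-2-hydroxy-1-(3,4,5-trimethoxyphenyl)propan-2-yl]-3,4-dimethoxy-6-(prop-2-en-1-yl)cyclohex-2-en-1-one | C=CC[C@]1(C(C)(O)Cc2cc(OC)c(OC)c(OC)c2)C[C@@H](OC)C(OC)=CC1=O
A1 | alternative 1 | (2R,3R,3aR,7aR)-3-methyl-3a-(prop-2-en-1-yl)-2-(3,4,5-trimethoxyphenyl)-3,3a,7,7a-tetrahydro-1-benzofuran-6(2H)-one | C=CC[C@]12C=CC(=O)C[C@H]1O[C@@H](c1cc(OC)c(OC)c(OC)c1)[C@@H]2C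
A2 | alternative 1 | 4-[(1R,2R)-1-hydroxy-1-(3,4,5-trimethoxyphenyl)propan-2-yl]-4-(prop-2-en-1-yl)cyclohexa-2,5-dien-1-one | C=CCC1([C@@H](C)[C@@H](O)c2cc(OC)c(OC)c(OC)c2)C=CC(=O)C=C1
A3 | alternative 2 | (8R,10R)-10-methoxy-8-[(2R)-1-oxo-1-(3,4,5-trimethoxyphenyl)propan-2-yl]-8-(prop-2-en-1-yl)-1,4-dioxaspiro[4.5]decan-7-one | C=CC[C@]1([C@@H](C)C(=O)c2cc(OC)c(OC)c(OC)c2)C[C@@H](OC)C2(OCCO2)CC1=O
A4 | alternative 2 | Se-phenyl 2-{2-[(1R)-1-methoxy-4-methyl-5-oxo-3-(prop-2-en-1-yl)-5-(3,4,5-trimethoxyphenyl)pent-3-en-1-yl]-1,3-dioxolan-2-yl}ethaneselenoate | O=C([Se]c1ccccc1)CC1(OCCO1)[C@H](OC)CC(CC=C)=C(C)C(=O)c1cc(OC)c(OC)c(OC)c1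
A5 | alternative 3 | (2R,3R,3aS)-5-methoxy-3-methyl-3a-(prop-2-en-1-yl)-2-(3,4,5-trimethoxyphenyl)-3,3a-dihydro-1-benzofuran-6(2H)-one | C=CC[C@]12C=C(OC)C(=O)C=C1O[C@@H](c1cc(OC)c(OC)c(OC)c1)[C@@H]2C
A6 | alternative 3 | (1S,2R)-1-[5-hydroxy-4-methoxy-2-(prop-2-en-1-yl)phenoxy]-1-(3,4,5-trimethoxyphenyl)propan-2-yl methanesulfonate | C=CCc1cc(OC)c(O)cc1O[C@@H](c1cc(OC)c(OC)c(OC)c1)[C@@H](C)OS(C)(=O)=O
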